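## Retrosynthetic overview

1. Target 22 ← fluoride desilylation of 21; ring C (the pyranone) is closed last by intramolecular Friedel–Crafts acylation (C4–C4a) of acid 19 onto ring A.
2. 19 ← Mitsunobu ether (O1–C2) between ring A phenol 16 (from phloroglucinol) and β-hydroxy imide 14, then removal of the auxiliary.
3. 14 ← key C2–C3 bond: Evans titanium-enolate aldol of arylacetyl imide 11 with formaldehyde (1,3,5-trioxane), which sets C3 as R.
4. 11 ← arylacetic acid 8 ← one-carbon homologation of chromene aldehyde 5.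
5. Ring order: the dimethylpyran ring of the ring B chromene first (propargyl-ether Claisen on 2,4-dihydroxybenzaldehyde), ring A bought intact, ring C last.

Assumption: the single stereocentre is C3 (R, as read from the SMILES); because it is a base-labile benzylic α-keto centre, every operation after the ketone exists is kept neutral to weakly acidic.

TIPS = triisopropylsilyl; TIPSO = (triisopropylsilyl)oxy.

## Route

Step 1
Reactants: 1 2,4-dihydroxybenzaldehyde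
Product: 2 2-hydroxy-4-(TIPSO)benzaldehyde
Conditions: TIPSCl (1.05 equiv), imidazole, DMF, 0 °C → rt
Reagents that add atoms: triisopropylsilyl chloride, CC(C)[Si](Cl)(C(C)C)C(C)C
Why: Selective O-silylation; the 2-OH is hydrogen-bonded to the formyl group and hindered, so the bulky silyl chloride takes only the 4-OH.

Step 2
Reactants: 2 2-hydroxy-4-(TIPSO)benzaldehyde; 3 3-chloro-3-methyl-1-butyne
Product: 4 2-[(2-methylbut-3-yn-2-yl)oxy]-4-(TIPSO)benzaldehyde
Conditions: DBU, CuCl2·2H2O (1 mol%), MeCN, 0 °C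
Reagents that add atoms: none
Why: Copper-catalysed propargylic etherification alkylates the one free phenol with the tertiary propargyl chloride under base mild enough to spare the aryl silyl ether.

Step 3
Reactants: 4 2-[(2-methylbut-3-yn-2-yl)oxy]-4-(TIPSO)benzaldehyde
Product: 5 2,2-dimethyl-5-(TIPSO)-2H-chromene-8-carbaldehyde
Conditions: N,N-diethylaniline, 180 °C
Reagents that add atoms: none
Why: Aromatic propargyl Claisen rearrangement to the only open ortho position (between the two oxygens), then 1,5-H shift and oxa-6π electrocyclisation, gives the chromene with its ring oxygen next to the formyl-bearing carbon.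

Step 4
Reactants: 5 2,2-dimethyl-5-(TIPSO)-2H-chromene-8-carbaldehyde
Product: 6 8-(2-methoxyethenyl)-2,2-dimethyl-5-(TIPSO)-2H-chromene (E/Z mixture)
Conditions: MeOCH2PPh3Cl, KOtBu, THF, 0 °C → rt
Reagents that add atoms: (methoxymethyl)triphenylphosphonium chloride, COC[P+](c1ccccc1)(c1ccccc1)c1ccccc1.[Cl-]
Why: Wittig olefination with the methoxymethylene ylide is the standard one-carbon homologation of an aryl aldehyde; the alkene geometry is irrelevant.

Step 5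
Reactants: 6 8-(2-methoxyethenyl)-2,2-dimethyl-5-(TIPSO)-2H-chromene
Product: 7 2-[2,2-dimethyl-5-(TIPSO)-2H-chromen-8-yl]acetaldehyde (used crude)
Conditions: 2 M HCl, THF, 50 °C
Reagents that add atoms: water, O
Why: Acid hydrolysis of the enol ether, which protonates far more readily than the chromene alkene, while aryl TIPS ethers are acid-stable.

Step 6
Reactants: 7 2-[2,2-dimethyl-5-(TIPSO)-2H-chromen-8-yl]acetaldehyde
Product: 8 2-[2,2-dimethyl-5-(TIPSO)-2H-chromen-8-yl]acetic acid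
Conditions: NaClO2, NaH2PO4, 2-methyl-2-butene, t-BuOH/H2O, 0 °C → rt
Reagents that add atoms: sodium chlorite, [Na+].[O-]Cl=O
Why: Pinnick oxidation converts the aldehyde to the acid, with excess 2-methyl-2-butene trapping HOCl before it can chlorinate ring B or the chromene alkene.

Step 7
Reactants: 8 2-[2,2-dimethyl-5-(TIPSO)-2H-chromen-8-yl]acetic acid; 9 (S)-4-benzyl-2-oxazolidinone
Product: 11 (S)-4-benzyl-3-{2-[2,2-dimethyl-5-(TIPSO)-2H-chromen-8-yl]acetyl}oxazolidin-2-one, via mixed pivalic anhydride 10 (not isolated)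
Conditions: PivCl, Et3N, THF, −20 °C; then LiCl, 9, −20 °C → rt
Reagents that add atoms: none
Why: N-acylation of the Evans auxiliary through the mixed pivalic anhydride, which is attacked only at the unhindered arylacetyl carbonyl.

Step 8
Reactants: 11 (S)-4-benzyl-3-{2-[2,2-dimethyl-5-(TIPSO)-2H-chromen-8-yl]acetyl}oxazolidin-2-one; 12 1,3,5-trioxane
Product: 14 (S)-4-benzyl-3-{(R)-2-[2,2-dimethyl-5-(TIPSO)-2H-chromen-8-yl]-3-hydroxypropanoyl}oxazolidin-2-one, via trichlorotitanium (Z)-enolate 13 (not isolated)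
Conditions: TiCl4, iPr2NEt, CH2Cl2, 0 °C; then 12, TiCl4, 0 °C; aq NH4Cl
Reagents that add atoms: none
Why: Evans titanium-enolate aldol with formaldehyde (hydroxymethylation): the chelated (Z)-enolate is attacked on the face opposite the benzyl group, which sets the α-carbon as R (the future C3); the minor diastereomer is removed by chromatography.

Step 9
Reactants: 15 phloroglucinol
Product: 16 3,5-bis(TIPSO)phenol
Conditions: TIPSCl (2.0 equiv), imidazole, DMF, 0 °C → rt; chromatography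
Reagents that add atoms: triisopropylsilyl chloride, CC(C)[Si](Cl)(C(C)C)C(C)C
Why: Statistical O-silylation of a cheap symmetric triphenol; the bis-ether is separated from mono- and tris-ethers, which are recycled.

Step 10
Reactants: 14 (S)-4-benzyl-3-{(R)-2-[2,2-dimethyl-5-(TIPSO)-2H-chromen-8-yl]-3-hydroxypropanoyl}oxazolidin-2-one; 16 3,5-bis(TIPSO)phenol
Product: 17 (S)-4-benzyl-3-{(R)-3-[3,5-bis(TIPSO)phenoxy]-2-[2,2-dimethyl-5-(TIPSO)-2H-chromen-8-yl]propanoyl}oxazolidin-2-one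
Conditions: PPh3, DIAD, toluene, 0 °C → rt
Reagents that add atoms: none
Why: Mitsunobu etherification of an unhindered primary alcohol with an acidic phenol; the stereocentre is untouched because allylic strain in the imide disfavours α-deprotonation.

Step 11
Reactants: 17 (S)-4-benzyl-3-{(R)-3-[3,5-bis(TIPSO)phenoxy]-2-[2,2-dimethyl-5-(TIPSO)-2H-chromen-8-yl]propanoyl}oxazolidin-2-one
Product: 19 (R)-3-[3,5-bis(TIPSO)phenoxy]-2-[2,2-dimethyl-5-(TIPSO)-2H-chromen-8-yl]propanoic acid, via peroxy acid 18 (not isolated)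
Conditions: LiOH, 30% H2O2, THF/H2O (3:1), 0 °C; then aq Na2SO3; 1 M HCl to pH 3
Reagents that add atoms: hydrogen peroxide, OO
Why: Hydroperoxide cleavage of the Evans imide attacks the exocyclic carbonyl selectively at 0 °C without epimerising the α-aryl centre, and aryl TIPS ethers tolerate the brief cold base.

Step 12
Reactants: 19 (R)-3-[3,5-bis(TIPSO)phenoxy]-2-[2,2-dimethyl-5-(TIPSO)-2H-chromen-8-yl]propanoic acid
Product: 21 (R)-3-[2,2-dimethyl-5-(TIPSO)-2H-chromen-8-yl]-5,7-bis(TIPSO)chroman-4-one, via mixed trifluoroacetic anhydride 20 (not isolated)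
Conditions: (CF3CO)2O (1.5 equiv), CH2Cl2, 0 °C → rt
Reagents that add atoms: none
Why: Intramolecular Friedel–Crafts acylation onto the phloroglucinol-type ring A, whose two positions ortho to the ether oxygen are equivalent; no base or strong Lewis acid is present, so the stereocentre and the chromene survive.

Step 13
Reactants: 21 (R)-3-[2,2-dimethyl-5-(TIPSO)-2H-chromen-8-yl]-5,7-bis(TIPSO)chroman-4-one
Product: 22 (R)-5,7-dihydroxy-3-(5-hydroxy-2,2-dimethyl-2H-chromen-8-yl)chroman-4-one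
Conditions: TBAF, AcOH (1:1.2), THF, 0 °C
Reagents that add atoms: none
Why: Fluoride cleavage of the three aryl silyl ethers under acetic acid buffering, so no phenoxide or fluoride base can enolise C3 and the R configuration is retained.

## Compound list

1 | 2,4-dihydroxybenzaldehyde | O=Cc1ccc(O)cc1O | starting material
2 | 2-hydroxy-4-(TIPSO)benzaldehyde | O=Cc1ccc(O[Si](C(C)C)(C(C)C)C(C)C)cc1O | intermediate
3 | 3-chloro-3-methyl-1-butyne | C#CC(C)(C)Cl | starting material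
4 | 2-[(2-methylbut-3-yn-2-yl)oxy]-4-(TIPSO)benzaldehyde | O=Cc1ccc(O[Si](C(C)C)(C(C)C)C(C)C)cc1OC(C)(C)C#C | intermediate
5 | 2,2-dimethyl-5-(TIPSO)-2H-chromene-8-carbaldehyde | CC1(C)C=Cc2c(O[Si](C(C)C)(C(C)C)C(C)C)ccc(C=O)c2O1 | intermediate
6 | 8-(2-methoxyethenyl)-2,2-dimethyl-5-(TIPSO)-2H-chromene (E/Z mixture) | CC1(C)C=Cc2c(O[Si](C(C)C)(C(C)C)C(C)C)ccc(C=COC)c2O1 | intermediate
7 | 2-[2,2-dimethyl-5-(TIPSO)-2H-chromen-8-yl]acetaldehyde | CC1(C)C=Cc2c(O[Si](C(C)C)(C(C)C)C(C)C)ccc(CC=O)c2O1 | intermediate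
8 | 2-[2,2-dimethyl-5-(TIPSO)-2H-chromen-8-yl]acetic acid | CC1(C)C=Cc2c(O[Si](C(C)C)(C(C)C)C(C)C)ccc(CC(=O)O)c2O1 | intermediate
9 | (S)-4-benzyl-2-oxazolidinone | O=C1N[C@@H](Cc2ccccc2)CO1 | starting material
10 | mixed anhydride of 8 with pivalic acid | CC1(C)C=Cc2c(O[Si](C(C)C)(C(C)C)C(C)C)ccc(CC(=O)OC(=O)C(C)(C)C)c2O1 | intermediate
11 | (S)-4-benzyl-3-{2-[2,2-dimethyl-5-(TIPSO)-2H-chromen-8-yl]acetyl}oxazolidin-2-one | CC1(C)C=Cc2c(O[Si](C(C)C)(C(C)C)C(C)C)ccc(CC(=O)N3C(=O)OC[C@@H]3Cc3ccccc3)c2O1 | intermediate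
12 | 1,3,5-trioxane | C1OCOCO1 | starting material
13 | trichlorotitanium (Z)-enolate of 11 | Cl[Ti](Cl)(Cl)O/C(=C\c1ccc(O[Si](C(C)C)(C(C)C)C(C)C)c2C=CC(C)(C)Oc12)N1C(=O)OC[C@@H]1Cc1ccccc1 | intermediate
14 | (S)-4-benzyl-3-{(R)-2-[2,2-dimethyl-5-(TIPSO)-2H-chromen-8-yl]-3-hydroxypropanoyl}oxazolidin-2-one | CC1(C)C=Cc2c(O[Si](C(C)C)(C(C)C)C(C)C)ccc([C@H](CO)C(=O)N3C(=O)OC[C@@H]3Cc3ccccc3)c2O1 | intermediate
15 | phloroglucinol | Oc1cc(O)cc(O)c1 | starting material
16 | 3,5-bis(TIPSO)phenol | Oc1cc(O[Si](C(C)C)(C(C)C)C(C)C)cc(O[Si](C(C)C)(C(C)C)C(C)C)c1 | intermediate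
17 | (S)-4-benzyl-3-{(R)-3-[3,5-bis(TIPSO)phenoxy]-2-[2,2-dimethyl-5-(TIPSO)-2H-chromen-8-yl]propanoyl}oxazolidin-2-one | CC1(C)C=Cc2c(O[Si](C(C)C)(C(C)C)C(C)C)ccc([C@H](COc3cc(O[Si](C(C)C)(C(C)C)C(C)C)cc(O[Si](C(C)C)(C(C)C)C(C)C)c3)C(=O)N3C(=O)OC[C@@H]3Cc3ccccc3)c2O1 | intermediate
18 | (R)-3-[3,5-bis(TIPSO)phenoxy]-2-[2,2-dimethyl-5-(TIPSO)-2H-chromen-8-yl]propaneperoxoic acid | CC1(C)C=Cc2c(O[Si](C(C)C)(C(C)C)C(C)C)ccc([C@H](COc3cc(O[Si](C(C)C)(C(C)C)C(C)C)cc(O[Si](C(C)C)(C(C)C)C(C)C)c3)C(=O)OO)c2O1 | intermediate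
19 | (R)-3-[3,5-bis(TIPSO)phenoxy]-2-[2,2-dimethyl-5-(TIPSO)-2H-chromen-8-yl]propanoic acid | CC1(C)C=Cc2c(O[Si](C(C)C)(C(C)C)C(C)C)ccc([C@H](COc3cc(O[Si](C(C)C)(C(C)C)C(C)C)cc(O[Si](C(C)C)(C(C)C)C(C)C)c3)C(=O)O)c2O1 | intermediate
20 | mixed anhydride of 19 with trifluoroacetic acid | CC1(C)C=Cc2c(O[Si](C(C)C)(C(C)C)C(C)C)ccc([C@H](COc3cc(O[Si](C(C)C)(C(C)C)C(C)C)cc(O[Si](C(C)C)(C(C)C)C(C)C)c3)C(=O)OC(=O)C(F)(F)F)c2O1 | intermediate
21 | (R)-3-[2,2-dimethyl-5-(TIPSO)-2H-chromen-8-yl]-5,7-bis(TIPSO)chroman-4-one | CC1(C)C=Cc2c(O[Si](C(C)C)(C(C)C)C(C)C)ccc([C@@H]3COc4cc(O[Si](C(C)C)(C(C)C)C(C)C)cc(O[Si](C(C)C)(C(C)C)C(C)C)c4C3=O)c2O1 | intermediate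
22 | (R)-5,7-dihydroxy-3-(5-hydroxy-2,2-dimethyl-2H-chromen-8-yl)chroman-4-one | CC1(C)C=Cc2c(O)ccc([C@@H]3COc4cc(O)cc(O)c4C3=O)c2O1 | target

## Step count and risks

Total step count: 13.
Longest linear sequence: 12 steps (1 → 22 through steps 1–8 and 10–13); step 9 is a one-step side branch.

**Step 8 (aldol).** The TiCl4-activated formaldehyde could also attack the electron-rich chromene alkene or ring B (Prins or Friedel–Crafts hydroxymethylation). The fallback sets out from 11 and comes back at 14. It drops Lewis-acid activation and makes the same bond as a base-only aldol. Imide 11 is deprotonated with LiN(SiMe3)2 in THF at −78 °C to the lithium (Z)-enolate F1. This is treated with monomeric formaldehyde gas (cracked paraformaldehyde in a nitrogen stream) and quenched cold with AcOH. Chelate-controlled attack anti to the benzyl group again gives 14; a lower diastereomer ratio is expected and the minor isomer is removed by chromatography.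

**Step 10 (Mitsunobu).** β-Elimination to the 2-arylacrylimide may compete with ether formation. The fallback sets out from 8 and comes back at 19. It forms the ether on a reduced relay that has no acidic α-hydrogen next to a carbonyl. Because the two CH2O arms swap roles on this relay, the mirror-image auxiliary is needed.
Acid 8 is coupled (PivCl, Et3N, LiCl, through 10) with bought (R)-4-benzyl-2-oxazolidinone to give the (R)-auxiliary imide F2. Its trichlorotitanium (Z)-enolate F3 reacts with 12 and TiCl4 to give the (S)-hydroxymethyl imide F4, the enantiomer of 14. TBSCl and imidazole give the TBS ether F5. LiBH4 (THF, MeOH, 0 °C) removes the auxiliary reductively to the (R)-mono-TBS diol F6. Mitsunobu coupling of F6 with 16 (PPh3, DIAD, toluene) gives the aryl ether F7. Catalytic camphorsulfonic acid in MeOH/CH2Cl2 at 0 °C removes only the alkyl TBS group, leaving the aryl TIPS ethers, to give the (S)-primary alcohol F8. TEMPO (cat.) with PhI(OAc)2 in MeCN/H2O oxidises F8 through the (R)-aldehyde F9 (not isolated) to acid 19.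

**Step 12 (Friedel–Crafts ring closure).** The mixed anhydride may be too weak an electrophile next to the bulky ortho TIPSO group, or trifluoroacetylation of ring A may compete. The fallback sets out from 19 and comes back at 21. It uses a discrete acylium-type acylation instead. Acid 19 is converted under neutral conditions with 1-chloro-N,N,2-trimethyl-1-propenylamine (CH2Cl2, 0 °C) into the (R)-acid chloride F10. This is cyclised with SnCl4 (1.1 equiv) in CH2Cl2 at −78 °C and quenched cold with aqueous NaHCO3 to give 21.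

## Further compounds

F1 | step 8 | lithium (Z)-enolate of 11 | [Li]O/C(=C\c1ccc(O[Si](C(C)C)(C(C)C)C(C)C)c2C=CC(C)(C)Oc12)N1C(=O)OC[C@@H]1Cc1ccccc1
F2 | step 10 | (R)-4-benzyl-3-{2-[2,2-dimethyl-5-(TIPSO)-2H-chromen-8-yl]acetyl}oxazolidin-2-one | CC1(C)C=Cc2c(O[Si](C(C)C)(C(C)C)C(C)C)ccc(CC(=O)N3C(=O)OC[C@H]3Cc3ccccc3)c2O1
F3 | step 10 | trichlorotitanium (Z)-enolate of F2 | Cl[Ti](Cl)(Cl)O/C(=C\c1ccc(O[Si](C(C)C)(C(C)C)C(C)C)c2C=CC(C)(C)Oc12)N1C(=O)OC[C@H]1Cc1ccccc1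
F4 | step 10 | (R)-4-benzyl-3-{(S)-2-[2,2-dimethyl-5-(TIPSO)-2H-chromen-8-yl]-3-hydroxypropanoyl}oxazolidin-2-one | CC1(C)C=Cc2c(O[Si](C(C)C)(C(C)C)C(C)C)ccc([C@@H](CO)C(=O)N3C(=O)OC[C@H]3Cc3ccccc3)c2O1
F5 | step 10 | (R)-4-benzyl-3-{(S)-3-[(tert-butyldimethylsilyl)oxy]-2-[2,2-dimethyl-5-(TIPSO)-2H-chromen-8-yl]propanoyl}oxazolidin-2-one | CC1(C)C=Cc2c(O[Si](C(C)C)(C(C)C)C(C)C)ccc([C@@H](CO[Si](C)(C)C(C)(C)C)C(=O)N3C(=O)OC[C@H]3Cc3ccccc3)c2O1
F6 | step 10 | (R)-3-[(tert-butyldimethylsilyl)oxy]-2-[2,2-dimethyl-5-(TIPSO)-2H-chromen-8-yl]propan-1-ol | CC1(C)C=Cc2c(O[Si](C(C)C)(C(C)C)C(C)C)ccc([C@@H](CO[Si](C)(C)C(C)(C)C)CO)c2O1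
F7 | step 10 | {(R)-3-[3,5-bis(TIPSO)phenoxy]-2-[2,2-dimethyl-5-(TIPSO)-2H-chromen-8-yl]propoxy}(tert-butyl)dimethylsilane | CC1(C)C=Cc2c(O[Si](C(C)C)(C(C)C)C(C)C)ccc([C@@H](CO[Si](C)(C)C(C)(C)C)COc3cc(O[Si](C(C)C)(C(C)C)C(C)C)cc(O[Si](C(C)C)(C(C)C)C(C)C)c3)c2O1
F8 | step 10 | (S)-3-[3,5-bis(TIPSO)phenoxy]-2-[2,2-dimethyl-5-(TIPSO)-2H-chromen-8-yl]propan-1-ol | CC1(C)C=Cc2c(O[Si](C(C)C)(C(C)C)C(C)C)ccc([C@@H](CO)COc3cc(O[Si](C(C)C)(C(C)C)C(C)C)cc(O[Si](C(C)C)(C(C)C)C(C)C)c3)c2O1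
F9 | step 10 | (R)-3-[3,5-bis(TIPSO)phenoxy]-2-[2,2-dimethyl-5-(TIPSO)-2H-chromen-8-yl]propanal | CC1(C)C=Cc2c(O[Si](C(C)C)(C(C)C)C(C)C)ccc([C@@H](C=O)COc3cc(O[Si](C(C)C)(C(C)C)C(C)C)cc(O[Si](C(C)C)(C(C)C)C(C)C)c3)c2O1
F10 | step 12 | (R)-3-[3,5-bis(TIPSO)phenoxy]-2-[2,2-dimethyl-5-(TIPSO)-2H-chromen-8-yl]propanoyl chloride | CC1(C)C=Cc2c(O[Si](C(C)C)(C(C)C)C(C)C)ccc([C@H](COc3cc(O[Si](C(C)C)(C(C)C)C(C)C)cc(O[Si](C(C)C)(C(C)C)C(C)C)c3)C(=O)Cl)c2O1
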